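## Structural features

The target (C20H35BrO2) is a single cyclohexane ring, numbered here C1 to C6. C1 is a CH carrying a (3S)-3-hydroxy-3-methylpent-4-enyl chain (C1' to C5'). C2 is an all-carbon quaternary centre with a methyl and a 4-methylpent-3-enyl (homoprenyl) group. C3 is a CHBr, C4 and C5 are CH2, and C6 is a C(CH3)OH.

Four ring stereocentres are contiguous (C6 R, C1 S, C2 S, C3 S). The fifth, C3' (S), sits two methylenes away from the ring and cannot be reached by substrate control.

In the chair that places the C1 chain, the homoprenyl group and the bromine equatorial, the C2 methyl and the C6 hydroxyl are 1,3-diaxial. Bromine is cis to the C2 methyl and trans to the homoprenyl group, and the C6 hydroxyl is cis to the C1 chain.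

The real difficulty is the pair C2/C3. The two alkyl groups on C2 (CH3 and CH2R) are sterically almost equal, and the secondary bromide at C3 is neopentyl. Substitution there is slow and competes with elimination and 1,2-methyl shift.

Fragile groups are:
- the trisubstituted alkene and the vinyl group (electrophilic bromine, acid);
- the tertiary allylic alcohol (ionisation, allylic transposition);
- the secondary bromide (radicals, low-valent metals, strong base);
- both tertiary alcohols (dehydration).

The key step exploits the vicinal pair C2/C3. The anti relation between the C3–Br bond and the C2–CH2 bond of the homoprenyl arm is what anti addition of Br+ and a migrating carbon across a C2=C3 double bond would produce. The migrating carbon can be supplied from C1 by a semipinacol 1,2-shift.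

## Logic of the disconnections

**20 back to 18 (through 19).** No skeletal bond is cut. The vinyl carbinol is traced to a 2,3-epoxy alcohol, because the C3' stereocentre is too far from the ring for substrate control and must come from a reagent. The forward step must open the epoxide reductively without touching the C3'–O bond or the secondary bromide.

**18 back to 17, and 17 back to 15.** The epoxide is traced to an E trisubstituted allylic alcohol. In 17 the C3'–CH3 bond and the C4'–C5' bond are cut, which leads to a terminal alkyne. The gain is that the side chain becomes a four-carbon unit with no stereochemistry. The demand is a syn carbometalation that tolerates a free tertiary alcohol and the bromide.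

**15 back to 14.** The C6–CH3 bond is cut. A methyl nucleophile adding to the C6 ketone must enter equatorially, anti to the axial C2 methyl, to give the axial hydroxyl. It must also be non-basic so that C1 is not epimerised.

**14 back to 13, and 13 back to 10 plus 11.** The C1–H bond and then the C1–C1' bond are cut. Compound 13 is an enol ether, a masked C6 ketone, and the side chain arrives by an sp2–sp3 cross-coupling at an enol triflate. The demands are a coupling that spares the C–Br bond and a protonation at C1 on the face anti to the C2 methyl.

**10 back to 9, 8 and 5.** The C6–O bond and the isopropylidene terminus are removed. The key step leaves the carbonyl at C1, so a 1,2-carbonyl transposition is needed. Oxygenating C6 first and then coupling at the C1 enol triflate achieves it without cationic rearrangements. The isopropylidene is added only after the two electrophilic oxidations, because a trisubstituted chain alkene would compete for electrophilic bromine and peracid.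

**5 back to 4 (key disconnection).** The C2–CH2 bond of the butenyl arm and the C3–Br bond are cut together, with the butenyl group returned to C1 of a tertiary allylic alcohol. The quaternary centre and the neopentyl bromide thus come from one trisubstituted alkene and one carbinol stereocentre. The forward step must attack the ring alkene rather than the terminal alkene, and the butenyl shift must outrun capture by the hydroxyl.

**4 back to 1 plus 2 (through 3).** The C1–butenyl bond is cut. This leaves a commercial enone and a commercial Grignard reagent. The demand is a catalyst-controlled 1,2-addition that sets the tertiary carbinol as S.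

## Other disconnections considered

**Alternative 1:** Cut C1–C2 together with C3–Br by a bromonium-initiated polyene cyclisation of (S)-geranyllinalool A1. Br+ would have to add at the internal 10,11-alkene, the 6,7-alkene would close the ring, and water would capture the cation. This is the route that comes to mind first. It is set aside for four reasons:
- A1 has three trisubstituted alkenes and the terminal one is the most accessible, so the bromonium ion would form at the wrong place unless the terminus is masked.
- The hydroxyl of the vinyl carbinol can capture the ring cation and give a cyclic ether.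
- A concerted anti addition places the new C6–O bond equatorial, which is the C6 epimer of the target.
- The remote carbinol cannot control the absolute sense of ring formation.

The chosen plan reaches the same anti C2/C3 relation by a stereospecific shift from a preformed stereocentre.

**Alternative 2:** Set C2 and C3 by an enzymatic desymmetrisation. A ketoreductase would reduce one of the two enantiotopic carbonyls of the prochiral 2,2-disubstituted dione A2 to the hydroxy ketone A3. Bromide would then be introduced by substitution with inversion. The enzyme step is attractive, but the C–Br bond would be made by SN2 at a neopentyl secondary carbinol next to a quaternary carbon. Elimination, 1,2-methyl shift and retro-aldol cleavage of the β-hydroxy ketone are all expected to compete. The chosen plan forms the C–Br bond and the quaternary centre in the same operation, with no substitution.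

**Alternative 3:** Cut C1–C2 as a convergent union of two halves by an Ireland–Claisen rearrangement of the geranyl ester A4 to the acid A5. A chair transition state would set the C1/C2 relation from the alkene and enolate geometries. It is set aside for three reasons:
- C3 remains the CH of a vinyl group, and no reliable method places an equatorial bromine there with the required regiochemistry.
- The ring would still have to be closed, and metathesis would compete with the homoprenyl alkene.
- A4 is achiral, so the absolute configuration would need an additional chiral controller.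

More steps would follow the key step, and the C–Br problem would remain.

Key step: step 2

Remark: ring atoms are numbered as in the target throughout (C1 CH with the side chain, C2 quaternary, C3 CHBr, C6 C(CH3)OH). L* in step 1 is the known bis(sulfonamide) diol ligand made from trans-cyclohexane-1,2-diamine and 10-camphorsulfonyl chloride; both antipodes are accessible and it is not counted as a step. Compounds 1, 2 and 11 are taken as commercial.

## Steps

Step 1
Reactants: 1 2-methylcyclohex-2-en-1-one; 2 but-3-en-1-ylmagnesium bromide
Product: 4 (1S)-1-(but-3-en-1-yl)-2-methylcyclohex-2-en-1-ol, via di(but-3-en-1-yl)zinc 3 (not isolated)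
Conditions: 2, ZnCl2, Et2O, 0 °C to rt; 1,4-dioxane, filter; then 1, Ti(OiPr)4 (1.2 equiv), L* (10 mol %, antipode giving the S alcohol), PhMe, rt
Reagents that add atoms: none
Why: Catalytic enantioselective 1,2-addition of a dialkylzinc to a ketone, promoted by Ti(OiPr)4 and a chiral bis(sulfonamide) diol ligand; 2-substituted cyclic enones suit this reaction because the α-substituent differentiates the two carbonyl flanks and suppresses conjugate addition, and the ligand antipode is chosen so that the butenyl group is delivered to the face that gives the S carbinol.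

Step 2
Reactants: 4 (1S)-1-(but-3-en-1-yl)-2-methylcyclohex-2-en-1-ol
Product: 5 (2S,3S)-3-bromo-2-(but-3-en-1-yl)-2-methylcyclohexan-1-one
Conditions: NBS (1.05 equiv), CH2Cl2, −20 °C to rt, dark
Reagents that add atoms: N-bromosuccinimide, BrN1C(=O)CCC1=O
Why: NBS should transfer Br+ to the trisubstituted ring alkene on the face anti to the pseudoaxial butenyl group; the unsymmetrical bromonium ion opens at the tertiary carbon C2 while the C1–butenyl bond, antiperiplanar to the breaking C2–Br bond, shifts to C2 and the hydroxyl oxygen closes the carbonyl, the proton going to the succinimide anion. The closest known reaction type is the halonium-induced semipinacol rearrangement of tertiary allylic alcohols to α-quaternary β-halo ketones, together with its epoxide counterpart, the Lewis-acid rearrangement of 2,3-epoxy alcohols. No ring is closed and the ring size is kept, because the ring bond C1–C6 lies near the alkene plane and is not aligned for migration. C2 is controlled by the carbinol stereocentre: the shift is suprafacial, so the butenyl group arrives on the face it occupied at C1 and the S alcohol gives 2S. C3 is controlled by anti addition: bromine ends opposite the migrated group and therefore cis to the methyl, 3S. The step needs chemoselectivity for the ring alkene over the terminal alkene, which the higher substitution and the assistance of the neighbouring carbinol should secure. It also needs the shift to outrun epoxide formation by the hydroxyl, which is favoured because A(1,2) strain with the C2 methyl places the larger butenyl group pseudoaxial and the hydroxyl pseudoequatorial. The β-bromo ketone cannot lose HBr towards the carbonyl because C2 bears no hydrogen.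

Step 3
Reactants: 5 (2S,3S)-3-bromo-2-(but-3-en-1-yl)-2-methylcyclohexan-1-one
Product: 8 (2S,3S)-3-bromo-2-(but-3-en-1-yl)-2-methyl-6-{[tri(propan-2-yl)silyl]oxy}cyclohexan-1-one (mixture of C6 epimers), via silyl enol ether 6 (not isolated), via silyloxy epoxide 7 (not isolated)
Conditions: TIPSOTf, Et3N, CH2Cl2, 0 °C to rt; then mCPBA, NaHCO3, CH2Cl2, −20 to 0 °C
Reagents that add atoms: triisopropylsilyl trifluoromethanesulfonate, CC(C)[Si](OS(=O)(=O)C(F)(F)F)(C(C)C)C(C)C; meta-chloroperbenzoic acid, OOC(=O)c1cccc(Cl)c1
Why: Rubottom oxidation; the ketone can enolise only towards C6 because C2 is quaternary, the electron-rich silyl enol ether should be epoxidised far faster than the terminal alkene, and 1,4-silyl migration opens the epoxide to the α-silyloxy ketone; the new C6 centre forms as a mixture and is erased in step 5.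

Step 4
Reactants: 8 (2S,3S)-3-bromo-2-(but-3-en-1-yl)-2-methyl-6-{[tri(propan-2-yl)silyl]oxy}cyclohexan-1-one
Product: 9 (2S,3S)-3-bromo-2-methyl-2-(4-methylpent-3-en-1-yl)-6-{[tri(propan-2-yl)silyl]oxy}cyclohexan-1-one
Conditions: 2-methylbut-2-ene (excess), second-generation Grubbs catalyst RuCl2(=CHPh)(PCy3)(H2IMes) (5 mol %), CH2Cl2, 40 °C
Reagents that add atoms: 2-methylbut-2-ene, CC=C(C)C
Why: Olefin cross-metathesis of a terminal alkene with 2-methylbut-2-ene should cap it as the isopropylidene terminus; it is placed after steps 2 and 3, which a trisubstituted chain alkene would not survive, and no stereocentre is touched.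

Step 5
Reactants: 9 (2S,3S)-3-bromo-2-methyl-2-(4-methylpent-3-en-1-yl)-6-{[tri(propan-2-yl)silyl]oxy}cyclohexan-1-one
Product: 10 (5S,6S)-5-bromo-6-methyl-6-(4-methylpent-3-en-1-yl)-2-{[tri(propan-2-yl)silyl]oxy}cyclohex-1-en-1-yl trifluoromethanesulfonate
Conditions: KN(SiMe3)2, THF, −78 °C; then PhNTf2, −78 to 0 °C
Reagents that add atoms: N-phenylbis(trifluoromethanesulfonimide), O=S(=O)(N(c1ccccc1)S(=O)(=O)C(F)(F)F)C(F)(F)F
Why: Enol triflate formation; the hydrogen on C6 is the only α-hydrogen, so a single enolate forms and is sulfonylated on oxygen, the bulky triisopropylsilyl group should resist oxygen-to-oxygen silyl migration in the enediolate, and the C6 stereocentre disappears.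

Step 6
Reactants: 10 (5S,6S)-5-bromo-6-methyl-6-(4-methylpent-3-en-1-yl)-2-{[tri(propan-2-yl)silyl]oxy}cyclohex-1-en-1-yl trifluoromethanesulfonate; 11 (4-bromobut-1-yn-1-yl)trimethylsilane
Product: 13 {[(3S,4S)-4-bromo-3-methyl-3-(4-methylpent-3-en-1-yl)-2-[4-(trimethylsilyl)but-3-yn-1-yl]cyclohex-1-en-1-yl]oxy}tri(propan-2-yl)silane, via alkylzinc bromide 12 (not isolated)
Conditions: 11, Zn dust, LiCl, THF, 50 °C; then 10, PdCl2(dppf) (5 mol %), THF/NMP, 60 °C
Reagents that add atoms: none
Why: Negishi coupling (sp2–sp3); zinc inserts into the primary C–Br bond of 11, zerovalent palladium inserts into the C–OTf bond while the hindered secondary C–Br bond should stay inert to this catalyst, and reductive elimination joins C1 to the side chain; the product is an enol ether, a masked C6 ketone, so the carbonyl has moved from C1 to C6.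

Step 7
Reactants: 13 {[(3S,4S)-4-bromo-3-methyl-3-(4-methylpent-3-en-1-yl)-2-[4-(trimethylsilyl)but-3-yn-1-yl]cyclohex-1-en-1-yl]oxy}tri(propan-2-yl)silane
Product: 14 (2S,3S,4S)-4-bromo-2-(but-3-yn-1-yl)-3-methyl-3-(4-methylpent-3-en-1-yl)cyclohexan-1-one
Conditions: TBAF (2.5 equiv), AcOH (2.5 equiv), THF, −78 to 0 °C
Reagents that add atoms: none
Why: Fluoride desilylation of the silyl enol ether and of the alkynylsilane; the enolate should be protonated at C1 axially, anti to the pseudoaxial C2 methyl in the half-chair with equatorial bromine (the other half-chair would put the proton donor syn-axial to the C–Br bond), which gives the epimer with side chain, homoprenyl group and bromine all equatorial, expected also to be the more stable one.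

Step 8
Reactants: 14 (2S,3S,4S)-4-bromo-2-(but-3-yn-1-yl)-3-methyl-3-(4-methylpent-3-en-1-yl)cyclohexan-1-one
Product: 15 (1R,2S,3S,4S)-4-bromo-2-(but-3-yn-1-yl)-1,3-dimethyl-3-(4-methylpent-3-en-1-yl)cyclohexan-1-ol
Conditions: MeLi, CeCl3 (4 equiv each), THF, −78 °C; aq. NH4Cl
Reagents that add atoms: methyllithium, [Li]C
Why: Organocerium 1,2-addition, non-basic so that C1 is not epimerised; the axial C2 methyl is syn-axial to the axial trajectory at C6, so methyl should enter equatorially and the new hydroxyl ends axial, cis to the C1 chain (C6 R in ring numbering).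

Step 9
Reactants: 15 (1R,2S,3S,4S)-4-bromo-2-(but-3-yn-1-yl)-1,3-dimethyl-3-(4-methylpent-3-en-1-yl)cyclohexan-1-ol
Product: 17 (1R,2S,3S,4S)-4-bromo-2-[(3E)-5-hydroxy-3-methylpent-3-en-1-yl]-1,3-dimethyl-3-(4-methylpent-3-en-1-yl)cyclohexan-1-ol, via alkenylalane 16 (not isolated)
Conditions: Me3Al (4 equiv), Cp2ZrCl2 (20 mol %), CH2Cl2, 0 °C to rt; volatiles removed; n-BuLi, hexane/THF, −78 °C; (CH2O)n, −78 °C to rt
Reagents that add atoms: trimethylaluminium, C[Al](C)C; formaldehyde (as paraformaldehyde), C=O
Why: Zirconium-catalysed carboalumination of a terminal alkyne (Negishi); syn addition places methyl on the internal carbon, and the derived alanate is trapped by formaldehyde with retention to give the E allylic alcohol; the trisubstituted alkene, the aluminium alkoxide and the secondary bromide are expected to be spectators.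

Step 10
Reactants: 17 (1R,2S,3S,4S)-4-bromo-2-[(3E)-5-hydroxy-3-methylpent-3-en-1-yl]-1,3-dimethyl-3-(4-methylpent-3-en-1-yl)cyclohexan-1-ol
Product: 18 (1R,2S,3S,4S)-4-bromo-2-{2-[(2S,3S)-3-(hydroxymethyl)-2-methyloxiran-2-yl]ethyl}-1,3-dimethyl-3-(4-methylpent-3-en-1-yl)cyclohexan-1-ol
Conditions: Ti(OiPr)4 (10 mol %), L-(+)-diethyl tartrate (12 mol %), t-BuOOH, 4 Å molecular sieves, CH2Cl2, −20 °C
Reagents that add atoms: tert-butyl hydroperoxide, CC(C)(C)OO
Why: Sharpless asymmetric epoxidation; only the allylic alcohol is epoxidised, and with L-(+)-tartrate an E 3,3-disubstituted allylic alcohol should give the (2S,3S)-epoxide, which fixes the future carbinol carbon as S independently of the ring.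

Step 11
Reactants: 18 (1R,2S,3S,4S)-4-bromo-2-{2-[(2S,3S)-3-(hydroxymethyl)-2-methyloxiran-2-yl]ethyl}-1,3-dimethyl-3-(4-methylpent-3-en-1-yl)cyclohexan-1-ol
Product: 20 (1R,2S,3S,4S)-4-bromo-2-[(3S)-3-hydroxy-3-methylpent-4-en-1-yl]-1,3-dimethyl-3-(4-methylpent-3-en-1-yl)cyclohexan-1-ol, via epoxy iodide 19 (not isolated)
Conditions: I2, PPh3, imidazole, CH2Cl2, 0 °C; then solvent exchange, Zn dust, AcOH, EtOH, rt
Reagents that add atoms: none
Why: Appel-type iodination of the primary alcohol, then zinc-mediated reductive opening of the iodomethyl epoxide (β-elimination), which gives the tertiary vinyl carbinol without touching the C–O bond of the stereocentre; tertiary alcohols should not react with the phosphonium iodide, and zinc in a protic medium is expected to insert into the primary C–I bond far faster than into the hindered secondary C–Br bond.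

## Compound list

1 | 2-methylcyclohex-2-en-1-one | CC1=CCCCC1=O | starting material
2 | but-3-en-1-ylmagnesium bromide | C=CCC[Mg]Br | starting material
3 | di(but-3-en-1-yl)zinc | C=CCC[Zn]CCC=C | intermediate (not isolated)
4 | (1S)-1-(but-3-en-1-yl)-2-methylcyclohex-2-en-1-ol | O[C@@]1(CCC=C)C(C)=CCCC1 | intermediate
5 | (2S,3S)-3-bromo-2-(but-3-en-1-yl)-2-methylcyclohexan-1-one | O=C1[C@](C)(CCC=C)[C@@H](Br)CCC1 | intermediate
6 | {[(5S,6S)-5-bromo-6-(but-3-en-1-yl)-6-methylcyclohex-1-en-1-yl]oxy}tri(propan-2-yl)silane | CC(C)[Si](C(C)C)(C(C)C)OC1=CCC[C@H](Br)[C@@]1(C)CCC=C | intermediate (not isolated)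
7 | {[(2S,3S)-3-bromo-2-(but-3-en-1-yl)-2-methyl-7-oxabicyclo[4.1.0]heptan-1-yl]oxy}tri(propan-2-yl)silane (epoxide diastereomers) | CC(C)[Si](C(C)C)(C(C)C)OC12OC1CC[C@H](Br)[C@@]2(C)CCC=C | intermediate (not isolated)
8 | (2S,3S)-3-bromo-2-(but-3-en-1-yl)-2-methyl-6-{[tri(propan-2-yl)silyl]oxy}cyclohexan-1-one (C6 epimers) | CC(C)[Si](C(C)C)(C(C)C)OC1CC[C@H](Br)[C@@](C)(CCC=C)C1=O | intermediate
9 | (2S,3S)-3-bromo-2-methyl-2-(4-methylpent-3-en-1-yl)-6-{[tri(propan-2-yl)silyl]oxy}cyclohexan-1-one (C6 epimers) | CC(C)[Si](C(C)C)(C(C)C)OC1CC[C@H](Br)[C@@](C)(CCC=C(C)C)C1=O | intermediate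
10 | (5S,6S)-5-bromo-6-methyl-6-(4-methylpent-3-en-1-yl)-2-{[tri(propan-2-yl)silyl]oxy}cyclohex-1-en-1-yl trifluoromethanesulfonate | CC(C)[Si](C(C)C)(C(C)C)OC1=C(OS(=O)(=O)C(F)(F)F)[C@](C)(CCC=C(C)C)[C@@H](Br)CC1 | intermediate
11 | (4-bromobut-1-yn-1-yl)trimethylsilane | C[Si](C)(C)C#CCCBr | starting material
12 | [4-(trimethylsilyl)but-3-yn-1-yl]zinc bromide | C[Si](C)(C)C#CCC[Zn]Br | intermediate (not isolated)
13 | {[(3S,4S)-4-bromo-3-methyl-3-(4-methylpent-3-en-1-yl)-2-[4-(trimethylsilyl)but-3-yn-1-yl]cyclohex-1-en-1-yl]oxy}tri(propan-2-yl)silane | CC(C)[Si](C(C)C)(C(C)C)OC1=C(CCC#C[Si](C)(C)C)[C@](C)(CCC=C(C)C)[C@@H](Br)CC1 | intermediate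
14 | (2S,3S,4S)-4-bromo-2-(but-3-yn-1-yl)-3-methyl-3-(4-methylpent-3-en-1-yl)cyclohexan-1-one | C#CCC[C@H]1[C@](C)(CCC=C(C)C)[C@@H](Br)CCC1=O | intermediate
15 | (1R,2S,3S,4S)-4-bromo-2-(but-3-yn-1-yl)-1,3-dimethyl-3-(4-methylpent-3-en-1-yl)cyclohexan-1-ol | C#CCC[C@H]1[C@](C)(CCC=C(C)C)[C@@H](Br)CC[C@@]1(C)O | intermediate
16 | {(1E)-4-[(1S,2S,3S,6R)-3-bromo-6-[(dimethylalumanyl)oxy]-2,6-dimethyl-2-(4-methylpent-3-en-1-yl)cyclohexyl]-2-methylbut-1-en-1-yl}dimethylalane | C[Al](C)/C=C(\C)CC[C@H]1[C@](C)(CCC=C(C)C)[C@@H](Br)CC[C@@]1(C)O[Al](C)C | intermediate (not isolated)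
17 | (1R,2S,3S,4S)-4-bromo-2-[(3E)-5-hydroxy-3-methylpent-3-en-1-yl]-1,3-dimethyl-3-(4-methylpent-3-en-1-yl)cyclohexan-1-ol | OC/C=C(\C)CC[C@H]1[C@](C)(CCC=C(C)C)[C@@H](Br)CC[C@@]1(C)O | intermediate
18 | (1R,2S,3S,4S)-4-bromo-2-{2-[(2S,3S)-3-(hydroxymethyl)-2-methyloxiran-2-yl]ethyl}-1,3-dimethyl-3-(4-methylpent-3-en-1-yl)cyclohexan-1-ol | OC[C@@H]1O[C@@]1(C)CC[C@H]2[C@](C)(CCC=C(C)C)[C@@H](Br)CC[C@@]2(C)O | intermediate
19 | (1R,2S,3S,4S)-4-bromo-2-{2-[(2S,3R)-3-(iodomethyl)-2-methyloxiran-2-yl]ethyl}-1,3-dimethyl-3-(4-methylpent-3-en-1-yl)cyclohexan-1-ol | IC[C@@H]1O[C@@]1(C)CC[C@H]2[C@](C)(CCC=C(C)C)[C@@H](Br)CC[C@@]2(C)O | intermediate (not isolated)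
20 | (1R,2S,3S,4S)-4-bromo-2-[(3S)-3-hydroxy-3-methylpent-4-en-1-yl]-1,3-dimethyl-3-(4-methylpent-3-en-1-yl)cyclohexan-1-ol | C=C[C@@](C)(O)CC[C@H]1[C@](C)(CCC=C(C)C)[C@@H](Br)CC[C@@]1(C)O | target

## Step count and least certain steps

Total step count: 11. Longest linear sequence: 11 steps (from 1).

**Step 2 (key step).** The bromonium ion may be captured by the hydroxyl oxygen to give a bromo epoxide instead of triggering the shift, the ring bond may migrate instead of the butenyl group, or bromine may add to the terminal alkene. All three are losses of chemoselectivity at the cationic stage. Fallback: set out from 4 and convert it into its trimethylsilyl ether {[(1S)-1-(but-3-en-1-yl)-2-methylcyclohex-2-en-1-yl]oxy}trimethylsilane F1. The oxygen of F1 can no longer close an epoxide, but it can still drive the 1,2-shift by losing the silyl group to the succinimide anion, so the rearrangement becomes a silyl-terminated semipinacol. The route is rejoined at 5.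

**Step 7.** Facial selectivity in the protonation at C1 may be poor, because the two groups on C2 differ little and only the C–Br bond and the ring conformation bias the faces. Fallback: set out from the epimer mixture of 14 and switch from kinetic to thermodynamic control. The mixture is equilibrated with an amine base, the all-equatorial epimer is separated, and the minor epimer is returned to the equilibration. No new compound is made and the route is rejoined at 14.

**Step 6.** Oxidative addition into the tetrasubstituted, electron-rich enol triflate next to a quaternary carbon may be slow, so that reduction of the triflate or protonation of the zinc reagent takes over. Fallback: set out from 9. The Grignard reagent [4-(trimethylsilyl)but-3-yn-1-yl]magnesium bromide F2 is made from 11, transmetalated with CeCl3 and added to the ketone of 9. This gives the tertiary alcohol (2S,3S)-3-bromo-2-methyl-2-(4-methylpent-3-en-1-yl)-6-{[tri(propan-2-yl)silyl]oxy}-1-[4-(trimethylsilyl)but-3-yn-1-yl]cyclohexan-1-ol F3. Syn dehydration across C1–C6 with the Burgess reagent then gives the enol ether, and the route is rejoined at 13.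

**Step 9.** The Lewis-acidic alane may ionise the secondary bromide, or n-BuLi may undergo lithium–bromine exchange before the alanate forms. Fallback: set out from 10 and bring in the methyl-branched alkene ready-made. The bromide {[(2E)-5-bromo-3-methylpent-2-en-1-yl]oxy}(tert-butyl)dimethylsilane F4 is prepared separately from a commercial C4 alkynol by the same carboalumination chemistry, at a stage where no secondary bromide is present. It is converted into the zinc reagent [(3E)-5-{[tert-butyl(dimethyl)silyl]oxy}-3-methylpent-3-en-1-yl]zinc bromide F5 and coupled with 10 as in step 6. This gives the enol ether {[(3S,4S)-4-bromo-2-[(3E)-5-{[tert-butyl(dimethyl)silyl]oxy}-3-methylpent-3-en-1-yl]-3-methyl-3-(4-methylpent-3-en-1-yl)cyclohex-1-en-1-yl]oxy}tri(propan-2-yl)silane F6. Fluoride then gives the ketone (2S,3S,4S)-4-bromo-2-[(3E)-5-hydroxy-3-methylpent-3-en-1-yl]-3-methyl-3-(4-methylpent-3-en-1-yl)cyclohexan-1-one F7. Methyl addition as in step 8 rejoins the route at 17.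

**Step 1.** The enantiomeric excess may be insufficient with a dialkylzinc that is made from a Grignard reagent, since residual magnesium salts can open a racemic background addition. Fallback: set out from 1 and 2, add 2 directly to 1 in the presence of CeCl3 to give racemic material, and resolve it by preparative chromatography on a chiral stationary phase. No new compound is made and the route is rejoined at 4.

## Further compounds

F1 | step 2 | {[(1S)-1-(but-3-en-1-yl)-2-methylcyclohex-2-en-1-yl]oxy}trimethylsilane | C[Si](C)(C)O[C@@]1(CCC=C)C(C)=CCCC1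
F0 | step 7 | none | none
F2 | step 6 | [4-(trimethylsilyl)but-3-yn-1-yl]magnesium bromide | C[Si](C)(C)C#CCC[Mg]Br
F3 | step 6 | (2S,3S)-3-bromo-2-methyl-2-(4-methylpent-3-en-1-yl)-6-{[tri(propan-2-yl)silyl]oxy}-1-[4-(trimethylsilyl)but-3-yn-1-yl]cyclohexan-1-ol (C1 and C6 epimers) | CC(C)[Si](C(C)C)(C(C)C)OC1CC[C@H](Br)[C@@](C)(CCC=C(C)C)C1(O)CCC#C[Si](C)(C)C
F4 | step 9 | {[(2E)-5-bromo-3-methylpent-2-en-1-yl]oxy}(tert-butyl)dimethylsilane | CC(C)(C)[Si](C)(C)OC/C=C(\C)CCBr
F5 | step 9 | [(3E)-5-{[tert-butyl(dimethyl)silyl]oxy}-3-methylpent-3-en-1-yl]zinc bromide | CC(C)(C)[Si](C)(C)OC/C=C(\C)CC[Zn]Br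
F6 | step 9 | {[(3S,4S)-4-bromo-2-[(3E)-5-{[tert-butyl(dimethyl)silyl]oxy}-3-methylpent-3-en-1-yl]-3-methyl-3-(4-methylpent-3-en-1-yl)cyclohex-1-en-1-yl]oxy}tri(propan-2-yl)silane | CC(C)[Si](C(C)C)(C(C)C)OC1=C(CC/C(C)=C/CO[Si](C)(C)C(C)(C)C)[C@](C)(CCC=C(C)C)[C@@H](Br)CC1
F7 | step 9 | (2S,3S,4S)-4-bromo-2-[(3E)-5-hydroxy-3-methylpent-3-en-1-yl]-3-methyl-3-(4-methylpent-3-en-1-yl)cyclohexan-1-one | OC/C=C(\C)CC[C@H]1[C@](C)(CCC=C(C)C)[C@@H](Br)CCC1=O
F0 | step 1 | none | none
A1 | alternative 1 | (3S,6E,10E)-3,7,11,15-tetramethylhexadeca-1,6,10,14-tetraen-3-ol ((S)-geranyllinalool) | C=C[C@@](C)(O)CC/C=C(\C)CC/C=C(\C)CCC=C(C)C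
A2 | alternative 2 | 2-methyl-2-(4-methylpent-3-en-1-yl)cyclohexane-1,3-dione | CC(C)=CCCC1(C)C(=O)CCCC1=O
A3 | alternative 2 | (2R,3R)-3-hydroxy-2-methyl-2-(4-methylpent-3-en-1-yl)cyclohexan-1-one | O=C1[C@](C)(CCC=C(C)C)[C@H](O)CCC1
A4 | alternative 3 | (2E)-3,7-dimethylocta-2,6-dien-1-yl hex-5-ynoate | C#CCCCC(=O)OC/C=C(\C)CCC=C(C)C
A5 | alternative 3 | (2S,3R)-2-(but-3-yn-1-yl)-3-methyl-3-(4-methylpent-3-en-1-yl)pent-4-enoic acid | OC(=O)[C@@H](CCC#C)[C@](C)(CCC=C(C)C)C=C
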